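**Plan**

- Retrosynthesis: the lactol stereocentre is traced back to a separable (S)-1-phenylethyl acetal of the racemic lactol. The lactol-lactone ring is opened to a masked 2-formylbenzoate, and the seven-membered depsidone ring is cut first at the ester C–O bond, then at the diaryl ether C–O bond on the ring A side.
- The hydroxymethyl carbon of ring B is then removed, and ring B is cut at two C–C bonds: ether-bearing carbon to lactol-bearing carbon, and phenol-bearing carbon to lactone-carbonyl-bearing carbon.
- Enabling feature: ring B is a hexasubstituted benzene whose phenol oxygen and diaryl-ether oxygen are para, with the carbons carrying the lactone carbonyl and the lactol carbon between them on one side. A 2-silyloxyfuran (four ring carbons, both oxygens) and an alkynoate (two ring carbons, both carbon substituents) leave exactly this pattern.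
- Forward: ring B is built first (step 4), ring A (made separately as a bromo benzoate) is attached through the new phenol, the C1 unit is added ortho to the second phenol, the depsidone ring is closed by lactonisation, and the lactol-lactone ring closes last on acid unmasking.
- Stereochemistry: the single stereocentre (R, lactol carbon) comes from separating the two (S)-1-phenylethyl acetal epimers, followed by neutral hydrogenolysis.

Key step: step 4

Remark: the lactol carbon of a 3-hydroxyphthalide can epimerise through the ring-opened formyl acid, so it is fixed only in the last two steps and the product should be kept free of acid and base.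

**Step 1**
Reactants: 1 tetronic acid
Product: 2 4-(benzyloxy)furan-2(5H)-one
Conditions: BnOH, TsOH·H2O (cat.), toluene, reflux, Dean–Stark
Reagents that add atoms: benzyl alcohol, OCc1ccccc1
Why: Acid-catalysed vinylogous Fischer esterification of the enolised 1,3-dicarbonyl unit, driven by azeotropic removal of water, should give the vinylogous benzyl ester.

**Step 2**
Reactants: 2 4-(benzyloxy)furan-2(5H)-one
Product: 3 4-(benzyloxy)-2-(triisopropylsilyloxy)furan
Conditions: iPr3SiOTf, NEt3, CH2Cl2, 0 °C; used without chromatography
Reagents that add atoms: triisopropylsilyl trifluoromethanesulfonate, CC(C)[Si](C(C)C)(C(C)C)OS(=O)(=O)C(F)(F)F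
Why: Soft enolisation of the butenolide with a silyl triflate and an amine (silyl dienol ether formation) should give the aromatic 2-silyloxyfuran.

**Step 3**
Reactants: 4 3,3-diethoxyprop-1-yne
Product: 6 tert-butyl 4,4-diethoxybut-2-ynoate, via lithium acetylide 5 (not isolated)
Conditions: n-BuLi, THF, −78 °C; Boc2O, −78 °C to rt; H2O
Reagents that add atoms: di-tert-butyl dicarbonate, CC(C)(C)OC(=O)OC(=O)OC(C)(C)C
Why: Deprotonation of the terminal alkyne and alkoxycarbonylation of the acetylide with Boc2O should give the tert-butyl ynoate with the aldehyde masked as its diethyl acetal.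

**Step 4**
Reactants: 3 4-(benzyloxy)-2-(triisopropylsilyloxy)furan (limiting), 6 tert-butyl 4,4-diethoxybut-2-ynoate (slight excess)
Product: 8 tert-butyl 4-(benzyloxy)-2-(diethoxymethyl)-3-hydroxy-6-(triisopropylsilyloxy)benzoate, via oxanorbornadiene 7 (not isolated)
Conditions: toluene, 60 °C, N2; chromatography on NEt3-deactivated silica
Reagents that add atoms: none
Why: The electron-rich 2-silyloxyfuran should add across the ynoate in a normal-demand Diels–Alder reaction (or its stepwise Michael/aldol equivalent), the unsubstituted C-5, activated by both the silyloxy and the benzyloxy group, bonding to the alkyne carbon β to the ester and the silyloxy-bearing C-2 to the α carbon, so that ring B closes in the [4+2] mode to the 7-oxanorbornadiene 7. The bridgehead silyloxy group then expels the bridging oxygen from C-2, the resulting cation being stabilised by the silyloxy and benzyloxy groups, and loss of the proton at the other bridgehead aromatises the ring, the former furan oxygen becoming the free phenol. The closest known reaction type is the cycloaddition and ring opening of 2-silyloxyfurans with acetylenic esters to para-hydroquinone monosilyl ethers. The two bridgehead stereocentres of 7 disappear on aromatisation, so no stereocentre has to be controlled. The step needs one regiochemical orientation, which pairing the most nucleophilic diene terminus with the β carbon of the ynoate should secure (the acetal leaves the ester as the only conjugating acceptor), and it needs the silyl group to stay on its oxygen, which the bulky triisopropylsilyl group and the furan as limiting component should ensure.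

**Step 5**
Reactants: 9 4-methoxy-2,5-dimethylaniline
Product: 10 2-bromo-4-methoxy-3,6-dimethylaniline
Conditions: NBS (1 equiv), MeCN, 0 °C, dark
Reagents that add atoms: N-bromosuccinimide, O=C1CCC(=O)N1Br
Why: Electrophilic aromatic bromination should go ortho to the amino group, the strongest donor, whose para position carries the methoxy group and whose other ortho position carries a methyl group.

**Step 6**
Reactants: 10 2-bromo-4-methoxy-3,6-dimethylaniline
Product: 12 3-bromo-2-iodo-5-methoxy-1,4-dimethylbenzene, via arenediazonium tosylate 11 (not isolated)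
Conditions: TsOH·H2O, NaNO2, KI, MeCN/H2O, 10 °C to rt
Reagents that add atoms: potassium iodide, [K+].[I-]
Why: Diazotisation and displacement by iodide (Sandmeyer-type iodination, which needs no copper) should replace the amino group by iodine.

**Step 7**
Reactants: 12 3-bromo-2-iodo-5-methoxy-1,4-dimethylbenzene
Product: 14 benzyl 2-bromo-4-methoxy-3,6-dimethylbenzoate, via arylmagnesium chloride 13 (not isolated)
Conditions: iPrMgCl·LiCl, THF, −40 °C; ClCO2Bn, −40 to 0 °C
Reagents that add atoms: benzyl chloroformate, O=C(Cl)OCc1ccccc1
Why: Iodine–magnesium exchange is far faster than bromine–magnesium exchange, so only the iodide position should be metallated, and acylation of the Grignard reagent by the chloroformate should give the benzyl ester with the bromide next to it.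

**Step 8**
Reactants: 8 tert-butyl 4-(benzyloxy)-2-(diethoxymethyl)-3-hydroxy-6-(triisopropylsilyloxy)benzoate, 14 benzyl 2-bromo-4-methoxy-3,6-dimethylbenzoate
Product: 15 benzyl 2-[6-(benzyloxy)-3-(tert-butoxycarbonyl)-2-(diethoxymethyl)-4-(triisopropylsilyloxy)phenoxy]-4-methoxy-3,6-dimethylbenzoate
Conditions: (CuOTf)2·C6H6 (cat.), 1-naphthoic acid, Cs2CO3, 4 Å molecular sieves, toluene, 110 °C
Reagents that add atoms: none
Why: Ullmann-type copper-catalysed diaryl ether synthesis, in which the ortho ester assists oxidative addition of the aryl bromide to the copper phenoxide, should join the two hindered rings, and the non-polar medium should keep the silyl ether in place.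

**Step 9**
Reactants: 15 the diaryl ether
Product: 16 benzyl 2-[6-(benzyloxy)-3-(tert-butoxycarbonyl)-2-(diethoxymethyl)-4-hydroxyphenoxy]-4-methoxy-3,6-dimethylbenzoate
Conditions: Bu4NF, AcOH, THF, 0 °C
Reagents that add atoms: none
Why: Fluoride-induced cleavage of the aryl silyl ether (desilylation) should free the phenol next to the tert-butyl ester while the hindered esters, the acetal and the benzyl ether are untouched.

**Step 10**
Reactants: 16 the phenol
Product: 17 benzyl 2-[6-(benzyloxy)-3-(tert-butoxycarbonyl)-2-(diethoxymethyl)-5-formyl-4-hydroxyphenoxy]-4-methoxy-3,6-dimethylbenzoate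
Conditions: MgCl2, NEt3, (CH2O)n, THF, reflux
Reagents that add atoms: paraformaldehyde (as formaldehyde), C=O
Why: Magnesium-mediated ortho-formylation of a phenol (Casnati–Skattebøl reaction) delivers formaldehyde within the magnesium phenoxide, so it should reach only the single free carbon ortho to the phenol on ring B and not the free position of ring A.

**Step 11**
Reactants: 17 the salicylaldehyde
Product: 18 benzyl 2-[6-(benzyloxy)-3-(tert-butoxycarbonyl)-2-(diethoxymethyl)-4-hydroxy-5-(hydroxymethyl)phenoxy]-4-methoxy-3,6-dimethylbenzoate
Conditions: NaBH4, THF/MeOH, 0 °C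
Reagents that add atoms: none
Why: Borohydride reduction of the aryl aldehyde should give the benzylic alcohol while the hindered tert-butyl and benzyl esters are not reduced.

**Step 12**
Reactants: 18 the 2-hydroxybenzyl alcohol
Product: 19 benzyl 2-{[5-(benzyloxy)-8-(tert-butoxycarbonyl)-7-(diethoxymethyl)-2,2-dimethyl-4H-1,3-benzodioxin-6-yl]oxy}-4-methoxy-3,6-dimethylbenzoate
Conditions: 2-methoxypropene (excess), PPTS (cat.), CH2Cl2, 0 °C
Reagents that add atoms: 2-methoxypropene, COC(C)=C
Why: Acid-catalysed ketalisation of the 2-hydroxybenzyl alcohol with an enol ether (acetonide formation) should mask the phenol and the primary alcohol together, the reactive enol ether being activated under acid too mild to ionise the aryl acetal and its excess taking up the methanol released.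

**Step 13**
Reactants: 19 the acetonide
Product: 20 2-{[8-(tert-butoxycarbonyl)-7-(diethoxymethyl)-5-hydroxy-2,2-dimethyl-4H-1,3-benzodioxin-6-yl]oxy}-4-methoxy-3,6-dimethylbenzoic acid
Conditions: H2 (1 atm), Pd/C, EtOAc, rt
Reagents that add atoms: none
Why: Catalytic hydrogenolysis should cleave the benzyl ether and the benzyl ester in one operation, the doubly flanked benzylic C–O bond of the benzodioxine being far slower to cleave, as known for acetonide-protected salicyl alcohols.

**Step 14**
Reactants: 20 the hydroxy acid
Product: 21 the protected depsidone: the dibenzo[b,e][1,4]dioxepin-11-one formed by ester formation between the ring A carboxyl group and the 5-hydroxyl group of the benzodioxine of 20, still carrying the tert-butyl ester, the diethyl acetal and the acetonide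
Conditions: DCC, DMAP (cat.), CH2Cl2, high dilution, rt
Reagents that add atoms: none
Why: Carbodiimide-mediated (Steglich-type) lactonisation of the ortho-aryloxy benzoic acid onto the neighbouring phenol should close the seven-membered depsidone ring, the only other hydroxyl groups being tied up in the acetonide.

**Step 15**
Reactants: 21 the protected depsidone
Product: 22 the racemic lactol (the target constitution with both configurations at the lactol carbon)
Conditions: CF3CO2H/H2O/CH2Cl2, 0 °C to rt
Reagents that add atoms: water, O
Why: Acidolysis of the tert-butyl ester and hydrolysis of the diethyl acetal and the acetonide should occur together, and the freed 2-formylbenzoic acid should close spontaneously to the 3-hydroxyphthalide (ring-chain tautomerism), the aryl ester of the depsidone being stable to acid.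

**Step 16**
Reactants: 22 the racemic lactol
Product: 23 the (S)-1-phenylethyl acetal with the (R)-configured acetal carbon (1-phenylethoxy group in place of the lactol hydroxyl group)
Conditions: (S)-1-phenylethanol (excess), PPTS (cat.), 4 Å molecular sieves, toluene, 50 °C; separation of the two epimers by chromatography or fractional crystallisation
Reagents that add atoms: (S)-1-phenylethanol, C[C@H](O)c1ccccc1
Why: Acid-catalysed pseudo-ester (acetal) formation of the 3-hydroxyphthalide with an enantiopure alcohol should give the two acetals epimeric at the acetal carbon, which are diastereomers and therefore separable, so that the (R) configuration is selected by this separation and not induced, and the material of the other configuration can be put back into the same acid equilibration.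

**Step 17**
Reactants: 23 the (R)-configured (S)-1-phenylethyl acetal
Product: 24 the target, (R)-configured at the lactol carbon
Conditions: H2 (1 atm), Pd(OH)2/C, EtOAc, rt; filtration and evaporation below rt
Reagents that add atoms: none
Why: Hydrogenolysis of the benzylic C–O bond of the 1-phenylethyl group breaks no bond at the acetal carbon, so the lactol should be released under neutral conditions with its (R) configuration retained.

**Compound list**

1 | tetronic acid | OC1=CC(=O)OC1 | starting material
2 | 4-(benzyloxy)furan-2(5H)-one | O=C1C=C(OCc2ccccc2)CO1 | intermediate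
3 | 4-(benzyloxy)-2-(triisopropylsilyloxy)furan | CC(C)[Si](C(C)C)(C(C)C)Oc1cc(OCc2ccccc2)co1 | intermediate
4 | 3,3-diethoxyprop-1-yne | C#CC(OCC)OCC | starting material
5 | lithium 3,3-diethoxyprop-1-yn-1-ide | [Li]C#CC(OCC)OCC | intermediate
6 | tert-butyl 4,4-diethoxybut-2-ynoate | CCOC(OCC)C#CC(=O)OC(C)(C)C | intermediate
7 | tert-butyl 5-(benzyloxy)-3-(diethoxymethyl)-1-(triisopropylsilyloxy)-7-oxabicyclo[2.2.1]hepta-2,5-diene-2-carboxylate (racemic) | CC(C)[Si](C(C)C)(C(C)C)OC12OC(C(OCc3ccccc3)=C1)C(C(OCC)OCC)=C2C(=O)OC(C)(C)C | intermediate
8 | tert-butyl 4-(benzyloxy)-2-(diethoxymethyl)-3-hydroxy-6-(triisopropylsilyloxy)benzoate | Oc1c(OCc2ccccc2)cc(O[Si](C(C)C)(C(C)C)C(C)C)c(C(=O)OC(C)(C)C)c1C(OCC)OCC | intermediate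
9 | 4-methoxy-2,5-dimethylaniline | COc1cc(C)c(N)cc1C | starting material
10 | 2-bromo-4-methoxy-3,6-dimethylaniline | COc1cc(C)c(N)c(Br)c1C | intermediate
11 | 2-bromo-4-methoxy-3,6-dimethylbenzenediazonium 4-methylbenzenesulfonate | COc1cc(C)c([N+]#N)c(Br)c1C.Cc1ccc(cc1)S(=O)(=O)[O-] | intermediate
12 | 3-bromo-2-iodo-5-methoxy-1,4-dimethylbenzene | COc1cc(C)c(I)c(Br)c1C | intermediate
13 | (2-bromo-4-methoxy-3,6-dimethylphenyl)magnesium chloride, LiCl complex | COc1cc(C)c([Mg]Cl)c(Br)c1C.[Li+].[Cl-] | intermediate
14 | benzyl 2-bromo-4-methoxy-3,6-dimethylbenzoate | COc1cc(C)c(C(=O)OCc2ccccc2)c(Br)c1C | intermediate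
15 | benzyl 2-[6-(benzyloxy)-3-(tert-butoxycarbonyl)-2-(diethoxymethyl)-4-(triisopropylsilyloxy)phenoxy]-4-methoxy-3,6-dimethylbenzoate | COc1cc(C)c(C(=O)OCc2ccccc2)c(Oc2c(OCc3ccccc3)cc(O[Si](C(C)C)(C(C)C)C(C)C)c(C(=O)OC(C)(C)C)c2C(OCC)OCC)c1C | intermediate
16 | benzyl 2-[6-(benzyloxy)-3-(tert-butoxycarbonyl)-2-(diethoxymethyl)-4-hydroxyphenoxy]-4-methoxy-3,6-dimethylbenzoate | COc1cc(C)c(C(=O)OCc2ccccc2)c(Oc2c(OCc3ccccc3)cc(O)c(C(=O)OC(C)(C)C)c2C(OCC)OCC)c1C | intermediate
17 | benzyl 2-[6-(benzyloxy)-3-(tert-butoxycarbonyl)-2-(diethoxymethyl)-5-formyl-4-hydroxyphenoxy]-4-methoxy-3,6-dimethylbenzoate | COc1cc(C)c(C(=O)OCc2ccccc2)c(Oc2c(OCc3ccccc3)c(C=O)c(O)c(C(=O)OC(C)(C)C)c2C(OCC)OCC)c1C | intermediate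
18 | benzyl 2-[6-(benzyloxy)-3-(tert-butoxycarbonyl)-2-(diethoxymethyl)-4-hydroxy-5-(hydroxymethyl)phenoxy]-4-methoxy-3,6-dimethylbenzoate | COc1cc(C)c(C(=O)OCc2ccccc2)c(Oc2c(OCc3ccccc3)c(CO)c(O)c(C(=O)OC(C)(C)C)c2C(OCC)OCC)c1C | intermediate
19 | benzyl 2-{[5-(benzyloxy)-8-(tert-butoxycarbonyl)-7-(diethoxymethyl)-2,2-dimethyl-4H-1,3-benzodioxin-6-yl]oxy}-4-methoxy-3,6-dimethylbenzoate | COc1cc(C)c(C(=O)OCc2ccccc2)c(Oc2c(OCc3ccccc3)c3COC(C)(C)Oc3c(C(=O)OC(C)(C)C)c2C(OCC)OCC)c1C | intermediate
20 | 2-{[8-(tert-butoxycarbonyl)-7-(diethoxymethyl)-5-hydroxy-2,2-dimethyl-4H-1,3-benzodioxin-6-yl]oxy}-4-methoxy-3,6-dimethylbenzoic acid | COc1cc(C)c(C(=O)O)c(Oc2c(O)c3COC(C)(C)Oc3c(C(=O)OC(C)(C)C)c2C(OCC)OCC)c1C | intermediate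
21 | protected depsidone (seven-membered lactone of 20; tert-butyl ester, diethyl acetal and acetonide retained) | COc1cc(C)c2c(c1C)Oc1c(c3COC(C)(C)Oc3c(C(=O)OC(C)(C)C)c1C(OCC)OCC)OC2=O | intermediate
22 | racemic lactol (target constitution, both configurations at the lactol carbon) | COc1cc(C)c2c(c1C)Oc1c(c(CO)c(O)c3c1C(O)OC3=O)OC2=O | intermediate
23 | (S)-1-phenylethyl acetal of the lactol, acetal carbon (R) | COc1cc(C)c2c(c1C)Oc1c(c(CO)c(O)c3c1[C@H](O[C@@H](C)c4ccccc4)OC3=O)OC2=O | intermediate
24 | CNP0321962.1, lactol carbon (R) | COc1cc(C)c2c(c1C)Oc1c(c(CO)c(O)c3c1[C@H](O)OC3=O)OC2=O | target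

**Step count and risks**

Total: 17 steps. Longest linear sequence: 13 steps (1, 2, 4, then 8 to 17; the ring A branch 5, 6, 7, then 8 to 17 is equally long).

The three steps most likely to fail:

Step 8. Both partners carry two ortho substituents, so the phenoxide and the aryl bromide may not meet at copper, and at 110 °C silyl transfer between phenoxides may set in. The fallback gives up copper catalysis for a metal-free arylation with a diaryliodonium salt, the method best suited to ethers with four ortho substituents. It sets out from 14, which halide exchange (CuI, NaI, trans-N,N′-dimethylcyclohexane-1,2-diamine, dioxane, 110 °C) should convert into benzyl 2-iodo-4-methoxy-3,6-dimethylbenzoate F1. Oxidation of F1 with mCPBA and TsOH·H2O in MeCN followed by 1,3,5-trimethoxybenzene should give [2-(benzyloxycarbonyl)-5-methoxy-3,6-dimethylphenyl](2,4,6-trimethoxyphenyl)iodonium tosylate F2. The potassium phenoxide of 8 (t-BuOK, THF, rt) should then attack the trivalent iodine of F2 and couple with the ring A aryl group, the electron-rich trimethoxyphenyl group staying on iodine, and the route is rejoined at 15.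

Step 4. The acetal-bearing ynoate is a weaker dienophile than an acetylenedicarboxylate, so the cycloaddition may be outrun by desilylation of the furan, by open-chain conjugate addition through C-3, or by transfer of the silyl group to the new phenol. The fallback forms the same two ring B bonds by an anionic annulation of the Hauser–Kraus type in place of the neutral cycloaddition. It sets out from 2 and 6: LiN(SiMe3)2 in THF at −78 °C should deprotonate 2 at C-5, the dienolate should add to the β carbon of 6, the allenolate should close onto the lactone carbonyl, and the bridged alkoxide should open and tautomerise, after aqueous work-up, to tert-butyl 4-(benzyloxy)-2-(diethoxymethyl)-3,6-dihydroxybenzoate F3. Silylation of F3 with iPr3SiOTf (1 equiv) and 2,6-lutidine at −78 °C should take the less hindered hydroxyl group next to the ester, the other being flanked by the benzyloxy and the diethoxymethyl group, and the route is rejoined at 8.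

Step 17. Hydrogenolysis may go on to cleave the benzylic hydroxymethyl group or the benzylic C–O bond of the lactone ring, and slow cleavage would leave time for epimerisation of the freed lactol. The fallback replaces hydrogenolysis by photochemical release. It sets out from 22, which (S)-1-(2-nitrophenyl)ethanol and PPTS in toluene should convert into two epimeric acetals, from which the (S)-1-(2-nitrophenyl)ethyl acetal with the (R)-configured acetal carbon F4 is separated. Irradiation of F4 at 365 nm in MeCN should cleave the nitrobenzylic C–O bond under neutral conditions without touching the acetal carbon, and the route is rejoined at 24.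

**Further compounds**

F1 | step 8 | benzyl 2-iodo-4-methoxy-3,6-dimethylbenzoate | COc1cc(C)c(C(=O)OCc2ccccc2)c(I)c1C
F2 | step 8 | [2-(benzyloxycarbonyl)-5-methoxy-3,6-dimethylphenyl](2,4,6-trimethoxyphenyl)iodonium 4-methylbenzenesulfonate | COc1cc(C)c(C(=O)OCc2ccccc2)c([I+]c2c(OC)cc(OC)cc2OC)c1C.Cc1ccc(cc1)S(=O)(=O)[O-]
F3 | step 4 | tert-butyl 4-(benzyloxy)-2-(diethoxymethyl)-3,6-dihydroxybenzoate | Oc1c(OCc2ccccc2)cc(O)c(C(=O)OC(C)(C)C)c1C(OCC)OCC
F4 | step 17 | (S)-1-(2-nitrophenyl)ethyl acetal of the lactol, acetal carbon (R) | COc1cc(C)c2c(c1C)Oc1c(c(CO)c(O)c3c1[C@H](O[C@@H](C)c4ccccc4[N+](=O)[O-])OC3=O)OC2=O
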